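## Retrosynthetic overview

- **Last bond, C2'–C3' (sp3–sp2):** Ni-catalysed reductive coupling of an (S)-2-(2-iodoethyl)chroman-6-ol with an (E)-alkenyl iodide that already carries the C9' carbinol.
- **Key step (chroman half):** Cu/bis(oxazoline) enantioselective oxycupration of an o-(3-methylbut-3-enyl)phenol closes the ring and sets C2. The resulting chroman-2-ylmethyl radical adds to a styryl sulfone, forming C1'–C2'.
- **After the key step:** the styryl group is cut to the two-carbon arm (O3/NaBH4), C6–OH is added by C–H borylation/oxidation, and the alcohol becomes the iodide. The phenol–alkene comes from o-cresol by ortho-bromination and Negishi coupling.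
- **Alkenyl iodide half, from pent-4-yn-1-ol:** carboalumination/iodination (E-C3'=C4'), oxidation/Wittig (E-C7'=C8'), Brown allylation (C9'), cross-metathesis (prenyl end).
- **Rings:** the arene is bought in as o-cresol; the dihydropyran ring is the only ring formed, in the key step.

Assumption: the sense of induction in the Cu/t-Bu-Box step is assigned by analogy with alkenol cyclisations; if correlation shows the opposite sense, the ligand antipode is used.

Note on descriptors: intermediates 5–8 are (S) by CIP rules but have the same spatial arrangement at C2 as the (2R) target; the descriptor changes only because the priorities of the two CH2 arms swap.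

## Route

**Step 1**
Reactants: 1, o-cresol (2-methylphenol)
Product: 2, 2-bromo-6-methylphenol
Conditions: NBS (1.0 equiv), i-Pr2NH (10 mol %), CH2Cl2, 0 °C → rt
Reagents that add atoms: N-bromosuccinimide, O=C1CCC(=O)N1Br
Why: Amine-mediated ortho-selective electrophilic bromination of a phenol; the only free ortho position is C6, and no stereocentre is formed.

**Step 2**
Reactants: 2, 2-bromo-6-methylphenol; 3, 4-bromo-2-methylbut-1-ene
Product: 4, 2-methyl-6-(3-methylbut-3-en-1-yl)phenol
Conditions: 3, Zn dust, LiCl, THF, 50 °C (gives RZnBr·LiCl, 2.3 equiv); then 2, Pd(OAc)2 (2 mol %), SPhos (4 mol %), THF, 25–50 °C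
Reagents that add atoms: none
Why: Negishi sp2–sp3 coupling; primary alkylzinc reagents with Pd/SPhos tolerate a free ArOH (the first equivalent is consumed as the zinc phenoxide) and the isolated 1,1-disubstituted alkene is untouched.

**Step 3 (key step)**
Reactants: 4, 2-methyl-6-(3-methylbut-3-en-1-yl)phenol
Product: 5, (S)-2,8-dimethyl-2-[(2E)-3-phenylprop-2-en-1-yl]chromane
Conditions: Cu(OTf)2 (20 mol %), (S,S)-t-Bu-Box (25 mol %), K2CO3 (1.5 equiv), (E)-PhCH=CHSO2Ph (2 equiv), 4 Å MS, PhCF3, 110 °C, Ar, no external oxidant
Reagents that add atoms: (E)-phenyl 2-phenylethenyl sulfone, O=S(=O)(/C=C/c1ccccc1)c1ccccc1 (transfers PhCH=CH; PhSO2 is lost)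
Why: Proposed new method: the L*Cu(II)–phenoxide adds across the alkene by ligand-controlled, enantiofacial cis-oxycupration (6-exo), which forms O1–C2 and sets the C2 quaternary stereocentre; C–Cu(II) homolysis gives the chroman-2-ylmethyl radical, which adds to the sulfonyl-bearing carbon of the styryl sulfone (forming C1'–C2') and expels PhSO2•, and PhSO2• re-oxidises Cu(I) to Cu(II), so no MnO2 or O2 is needed and the oxidisable 2,6-dialkylphenol is not exposed to a bulk oxidant; the closest known reactions are Cu(II)/bis(oxazoline) enantioselective carboetherification and carboamination of 1,1-disubstituted alkenols and N-aryl sulfonamides with vinylarenes (same oxycupration/homolysis/radical-addition sequence; a sulfonamide N–H has acidity similar to a phenol) and radical alkenylation with β-sulfonylstyrenes.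

**Step 4**
Reactants: 5, (S)-2,8-dimethyl-2-[(2E)-3-phenylprop-2-en-1-yl]chromane
Product: 6, 2-[(2S)-2,8-dimethylchroman-2-yl]ethan-1-ol
Conditions: O3, CH2Cl2/MeOH 3:1, −78 °C, Sudan III end-point; then NaBH4, −78 → 0 °C
Reagents that add atoms: ozone, [O-][O+]=O
Why: Ozonolysis with reductive work-up cleaves the styryl alkene far faster than the aryl ether ring, and the β-aryloxy aldehyde is reduced in situ before it can undergo retro-oxa-Michael opening; C2 is quaternary and untouched (benzyl alcohol is the by-product).

**Step 5**
Reactants: 6, 2-[(2S)-2,8-dimethylchroman-2-yl]ethan-1-ol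
Product: 7, (2S)-2-(2-hydroxyethyl)-2,8-dimethylchroman-6-ol
Conditions: [Ir(OMe)(cod)]2 (1.5 mol %), dtbpy (3 mol %), B2pin2 (1.6 equiv), THF, 80 °C; then 30 % H2O2, aq NaOH, THF, 0 °C
Reagents that add atoms: hydrogen peroxide, OO (supplies the phenolic O; boron from B2pin2 is not retained)
Why: Sterically controlled Ir-catalysed arene C–H borylation followed by one-pot oxidation; C6 is the only aromatic C–H without an ortho substituent (C5 is next to the ring CH2, C7 next to the 8-methyl), and the free alcohol is only transiently O-borylated.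

**Step 6**
Reactants: 7, (2S)-2-(2-hydroxyethyl)-2,8-dimethylchroman-6-ol
Product: 8, (2S)-2-(2-iodoethyl)-2,8-dimethylchroman-6-ol
Conditions: PPh3, I2, imidazole (pre-mixed), CH2Cl2, 0 °C → rt
Reagents that add atoms: iodine, II
Why: Appel iodination is selective for the primary aliphatic alcohol over the phenol (as in the tyrosol to 4-(2-iodoethyl)phenol conversion), and pre-forming Ph3P·I2 avoids ring iodination.

**Step 7**
Reactants: 9, pent-4-yn-1-ol
Product: 10, (E)-5-iodo-4-methylpent-4-en-1-ol
Conditions: Me3Al (3 equiv), Cp2ZrCl2 (0.25 equiv), CH2Cl2, 0 °C → rt; then I2, THF, −30 → 0 °C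
Reagents that add atoms: trimethylaluminium, C[Al](C)C; iodine, II
Why: Negishi Zr-catalysed syn-carboalumination places Me on the internal carbon and Al on the terminus, and iodinolysis with retention gives the (E)-iodoalkene that becomes the target's C3'=C4' bond.

**Step 8**
Reactants: 10, (E)-5-iodo-4-methylpent-4-en-1-ol
Product: 11, (2E,6E)-7-iodo-2,6-dimethylhepta-2,6-dienal
Conditions: TEMPO (10 mol %), PhI(OAc)2 (1.1 equiv), CH2Cl2, rt; then Ph3P=C(CH3)CHO (1.3 equiv), PhMe, 80 °C (one pot)
Reagents that add atoms: 2-(triphenylphosphoranylidene)propanal, CC(C=O)=P(c1ccccc1)(c1ccccc1)c1ccccc1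
Why: One-pot TEMPO/BAIB oxidation then Wittig olefination with a formyl-stabilised ylide, which gives the (E)-2-methyl enal (typically >20:1) that becomes C7'=C8'.

**Step 9**
Reactants: 11, (2E,6E)-7-iodo-2,6-dimethylhepta-2,6-dienal
Product: 12, (4R,5E,9E)-10-iodo-5,9-dimethyldeca-1,5,9-trien-4-ol
Conditions: (+)-Ipc2B(allyl) [from (+)-Ipc2BOMe (derived from (−)-α-pinene) and allylMgBr, salt-free], Et2O, −78 °C; then NaOH, H2O2, 0 °C
Reagents that add atoms: (+)-B-allyldiisopinocampheylborane, C=CCB(C1CC2CC(C1C)C2(C)C)C1CC2CC(C1C)C2(C)C
Why: Brown allylation through a closed chair transition state with reagent control; (+)-Ipc2B(allyl) attacks the face that turns benzaldehyde into (R)-1-phenylbut-3-en-1-ol, which here gives the (R) carbinol (C9'), with clean 1,2-addition to the enal and about 90–95 % ee expected.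

**Step 10**
Reactants: 12, (4R,5E,9E)-10-iodo-5,9-dimethyldeca-1,5,9-trien-4-ol
Product: 13, (1E,5E,7R)-1-iodo-2,6,10-trimethylundeca-1,5,9-trien-7-ol
Conditions: Grubbs II (5 mol %), 2-methylbut-2-ene (excess, co-solvent), CH2Cl2, 40 °C
Reagents that add atoms: 2-methylbut-2-ene, CC=C(C)C (supplies =C(CH3)2)
Why: Olefin cross-metathesis converts the terminal allyl group into prenyl; the trisubstituted alkene and the trisubstituted iodoalkene are inert to the Ru carbene, and the free alcohol and C9' are unaffected.

**Step 11**
Reactants: 8, (2S)-2-(2-iodoethyl)-2,8-dimethylchroman-6-ol; 13, (1E,5E,7R)-1-iodo-2,6,10-trimethylundeca-1,5,9-trien-7-ol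
Product: 14, sargachromanol C, (2R)-2-[(3E,7E,9R)-9-hydroxy-4,8,12-trimethyltrideca-3,7,11-trien-1-yl]-2,8-dimethylchroman-6-ol
Conditions: NiI2·xH2O (10 mol %), 4,4'-di-tert-butyl-2,2'-bipyridine (10 mol %), Zn dust (2.5 equiv), NaI (0.25 equiv), DMA, 25–40 °C; 8 (1.5 equiv), 13 (1.0 equiv)
Reagents that add atoms: none
Why: Ni-catalysed reductive cross-electrophile coupling: Ni(0) inserts into the C(sp2)–I bond, the primary alkyl radical from 8 is captured by the alkenyl–Ni(II) species, and reductive elimination forms C2'–C3' with retention of the E geometry; free OH groups are tolerated and neither stereocentre is involved.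

## Compound list

1 | o-cresol (2-methylphenol) | Cc1ccccc1O | starting material
2 | 2-bromo-6-methylphenol | Cc1cccc(Br)c1O | intermediate
3 | 4-bromo-2-methylbut-1-ene | C=C(C)CCBr | starting material
4 | 2-methyl-6-(3-methylbut-3-en-1-yl)phenol | C=C(C)CCc1cccc(C)c1O | intermediate
5 | (S)-2,8-dimethyl-2-[(2E)-3-phenylprop-2-en-1-yl]chromane | c1ccccc1/C=C/C[C@]2(C)CCc3cccc(C)c3O2 | intermediate
6 | 2-[(2S)-2,8-dimethylchroman-2-yl]ethan-1-ol | OCC[C@]1(C)CCc2cccc(C)c2O1 | intermediate
7 | (2S)-2-(2-hydroxyethyl)-2,8-dimethylchroman-6-ol | OCC[C@]1(C)CCc2cc(O)cc(C)c2O1 | intermediate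
8 | (2S)-2-(2-iodoethyl)-2,8-dimethylchroman-6-ol | ICC[C@]1(C)CCc2cc(O)cc(C)c2O1 | intermediate
9 | pent-4-yn-1-ol | C#CCCCO | starting material
10 | (E)-5-iodo-4-methylpent-4-en-1-ol | OCCC/C(C)=C/I | intermediate
11 | (2E,6E)-7-iodo-2,6-dimethylhepta-2,6-dienal | O=C/C(C)=C/CC/C(C)=C/I | intermediate
12 | (4R,5E,9E)-10-iodo-5,9-dimethyldeca-1,5,9-trien-4-ol | C=CC[C@@H](O)/C(C)=C/CC/C(C)=C/I | intermediate
13 | (1E,5E,7R)-1-iodo-2,6,10-trimethylundeca-1,5,9-trien-7-ol | CC(C)=CC[C@@H](O)/C(C)=C/CC/C(C)=C/I | intermediate
14 | sargachromanol C | CC(C)=CC[C@@H](O)/C(C)=C/CC/C(C)=C/CC[C@]1(C)CCc2cc(O)cc(C)c2O1 | target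

## Summary

Total steps: 11. Longest linear sequence: 7 (steps 1–6, then 11).

Steps most likely to fail, with fallbacks:

1. **Step 3 (Cu oxycupration/radical styrylation).** The Cu(II)–phenoxide may instead undergo one-electron phenol oxidation and coupling, or acid-type cyclisation to achiral 2,2,8-trimethylchroman, and 6-exo enantioselectivity with a phenol is untested. Fallback: set C2 by enantioselective Pd(II) Wacker-type cyclisation/methoxycarbonylation of 4 (BOXAX-type ligand, p-benzoquinone, CO/MeOH) to the chroman-2-acetate, then LiAlH4 to reach 6 and rejoin at step 5.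

2. **Step 11 (Ni reductive coupling).** Homodimers of either iodide, reduction of the alkyl iodide, or interference from the phenol are possible. Fallback: protect 8 (TBS) and 13 (TES), convert the alkyl iodide to the B-alkyl-9-BBN borinate (t-BuLi, B-OMe-9-BBN) and join by Pd-catalysed B-alkyl Suzuki–Miyaura coupling, then desilylate.

3. **Step 5 (C–H borylation/oxidation).** O-borylation may consume reagent, and the electron-rich chromanol may over-oxidise to a quinone during the B→OH step. Fallback: install the C6 oxygen before ring closure by oxidising phenol 4 to the p-quinone (Fremy's salt), reducing it, mono-pivaloylating the unhindered OH, carrying the para-blocked phenol through step 3, and cleaving the ester after the coupling.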